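**Plan**

- Cuts: the C2 ester/C1 acid pair goes back to a meso cyclobutane-1,2-dicarboxylic anhydride. Each pyranone is opened at O1'–C2' and then cut at C2'–C3' (loss of CO2, one molecule per ring) to a bis(1,3-diketone). C4'–C5' is cut to a bis(methyl ketone), and the cyclobutane bonds C2–C3 and C1–C4 to dimethylmaleic anhydride plus a cyclic cis-butenediol acetonide.
- Forward: the cyclobutane forms first by [2+2]. Both side chains are then grown in parallel (C5' from MeLi, C4'/C3' from a propanoyl unit, C2' from CO2). Both pyranone rings close together by lactonisation. The C1/C2 arms are oxidised last, closed to the anhydride and opened with methanol.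
- Enabling feature: in each pyranone ring C2' is a lone carboxyl carbon bonded to the methyl-bearing C3', and C3 and C4 of the cyclobutane are quaternary, so each diketone arm has only one site (the future C3') for its second deprotonation.
- Stereochemistry: the relative configuration of C1–C4 comes from the cis-anti-cis photoadduct and stays meso through step 12. The absolute configuration comes from the quinidine-mediated methanolysis of the meso anhydride in step 13.

Key step: step 6

Numbering: cyclobutane atoms as in the target (C1 bears CO2H, C2 bears CO2Me, C3 is next to C2, C4 next to C1); pyranone atoms are O1', C2'–C6'. Face β carries the C1/C2 carbon substituents and both methyls; face α carries H-1, H-2 and the C3/C4 carbon substituents.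

Assumption: the sense of the quinidine-mediated methanolysis is assigned by analogy with simple cis-fused meso anhydrides (methanol delivered to the carbonyl on the carbon that becomes C2); if it proves opposite, quinine would be used in the same way.

**Route**

Step 1
Reactants: 1 2,3-dimethylmaleic anhydride; 2 4,7-dihydro-2,2-dimethyl-1,3-dioxepine
Product: 3 meso cis-anti-cis photoadduct (3,4-dimethylcyclobutane-3,4-dicarboxylic anhydride whose C1 and C2 are cis-bridged by CH2–O–C(CH3)2–O–CH2; anhydride ring on face α, dioxepane CH2 groups and both methyls on face β)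
Conditions: hν (medium-pressure Hg lamp, Pyrex), acetophenone (0.2 equiv), 2 (4 equiv), MeCN, 15 °C; crystallisation
Reagents that add atoms: none
Why: Triplet-sensitised [2+2] photocycloaddition of dimethylmaleic anhydride to a cyclic cis-alkene is a standard cyclobutane synthesis; both ring fusions must be cis because both partners are cyclic, and closure of the 1,4-biradical is expected to favour the cis-anti-cis adduct that keeps the anhydride ring away from the dioxepane ring, which sets the relative configuration of all four ring carbons (any cis-syn-cis isomer is removed by crystallisation).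

Step 2
Reactants: 3 meso photoadduct anhydride
Product: 4 dilithium cis-3,4-dicarboxylate of the same core (acetonide retained)
Conditions: LiOH·H2O (2.0 equiv), THF/H2O, rt; evaporate, dry (toluene azeotrope, vacuum, 80 °C)
Reagents that add atoms: lithium hydroxide, [Li+].[OH-]
Why: Saponification of a cyclic anhydride with exactly two equivalents of LiOH gives the dry dilithium salt directly, so no acid ever meets the acetonide and the hindered diacid has no chance to reclose.

Step 3
Reactants: 4 dilithium cis-3,4-dicarboxylate
Product: 6 meso bis(methyl ketone) (3,4-diacetyl compound), via tetralithium bis(gem-diolate) 5 (not isolated)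
Conditions: MeLi (5 equiv), THF/Et2O, 0 °C → rt; inverse quench into ice-cold aq NH4Cl
Reagents that add atoms: methyllithium, [Li]C
Why: Addition of an organolithium to a lithium carboxylate (the carboxylate-to-ketone reaction) stops at the gem-dilithioxy stage, which survives until hydrolysis, so each carboxylate becomes an acetyl group; the inverse buffered quench keeps free ketone away from residual MeLi and spares the acetonide, and the quaternary C3 and C4 cannot epimerise.

Step 4
Reactants: 7 propanoyl chloride; 8 1H-benzotriazole
Product: 9 1-propanoyl-1H-benzotriazole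
Conditions: Et3N (1.1 equiv), CH2Cl2, 0 °C → rt
Reagents that add atoms: none
Why: N-Acylation of benzotriazole by an acid chloride gives a stable, neutral acyl donor (N-acylbenzotriazole formation) suited to C-acylation under mild conditions.

Step 5
Reactants: 6 meso bis(methyl ketone); 9 1-propanoyl-1H-benzotriazole (2.4 equiv)
Product: 10 meso bis(1,3-diketone) (C3 and C4 each carry a 1,3-dioxopentyl arm, C(=O)CH2C(=O)CH2CH3)
Conditions: MgBr2·OEt2 (5 equiv), i-Pr2NEt (6 equiv), CH2Cl2, rt; cold 10% aq citric acid work-up
Reagents that add atoms: none
Why: Soft enolisation of a methyl ketone with MgBr2·OEt2 and a tertiary amine followed by C-acylation with an N-acylbenzotriazole is an established 1,3-diketone synthesis; only the CH3 of each acetyl can enolise because the other α-carbon is quaternary, the low standing concentration of magnesium enolate disfavours aldol closure between the two cis arms, and each product arm is held as an unreactive magnesium diketonate chelate.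

Step 6
Reactants: 10 meso bis(1,3-diketone); 11 carbon dioxide (2 equiv taken up, one per arm; supplied in excess)
Product: 13 bis(3,5-dioxo acid), via tetralithium bis(dienolate) 12 (not isolated)
Conditions: LiN(i-Pr)2 (4.6 equiv), THF, −78 → 0 °C; CO2 (dry gas, excess), −78 → 0 °C; cold 0.5 M HCl to pH 3, EtOAc, 0 °C; used at once
Reagents that add atoms: carbon dioxide, O=C=O
Why: Two equivalents of LiN(i-Pr)2 per arm first remove the central C5' proton and then the much less acidic proton of the ethyl CH2 (C3'), giving a tetralithium bis(dienolate) whose two terminal carbanions are the most basic and most nucleophilic sites and each add to one molecule of CO2, so that two molecules of CO2 are built in and both C2'–C3' bonds form. The closest known reaction type is the terminal carboxylation of 1,3-diketone dianions to 3,5-dioxo acids, run here in two directions on one molecule. No ring closes in this step; both pyranone rings close in step 7. The two new C3' methine centres form without control as a mixture, which is harmless because they become sp2 on aromatisation, and the four cyclobutane stereocentres are untouched. The selectivity needed is site selectivity for C3' over C5', and the substrate secures it: the other α-carbon of each arm is the hydrogen-free ring carbon C3 or C4, so the second anion can form only at C3', and the delocalised C5' position is far less nucleophilic. Complete deprotonation of both arms before CO2 is admitted leaves no neutral carbonyl for aldol reaction between the arms.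

Step 7
Reactants: 13 bis(3,5-dioxo acid)
Product: 15 meso bis(4-hydroxy-3-methyl-2-oxo-2H-pyran-6-yl) acetonide, via bis(acetic mixed anhydride) 14 (not isolated)
Conditions: Ac2O (neat), rt, 16 h; evaporate (toluene azeotrope)
Reagents that add atoms: none
Why: Acetic anhydride activates each carboxyl as a mixed anhydride that is attacked by the enol oxygen on C6' (6-exo-trig lactonisation, the established cyclodehydration of 3,5-dioxo acids), and tautomerisation to the aromatic 4-hydroxy-2-pyranone erases the C3' stereocentres; the medium contains no strong acid, so the acetonide should survive.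

Step 8
Reactants: 15 meso bis(4-hydroxypyranone) acetonide
Product: 16 meso bis(4-methoxy-3-methyl-2-oxo-2H-pyran-6-yl) acetonide
Conditions: Me2SO4 (2.5 equiv), K2CO3 (3 equiv), acetone, reflux
Reagents that add atoms: dimethyl sulfate, COS(=O)(=O)OC
Why: O-Alkylation of the vinylogous acid of a 4-hydroxy-2-pyranone with dimethyl sulfate and K2CO3 in acetone (Williamson-type methylation) is known to favour the 4-methoxy-2-pyranone over the 2-methoxy-4-pyranone isomer.

Step 9
Reactants: 16 meso bis(4-methoxypyranone) acetonide
Product: 17 meso diol (cis-1,2-bis(hydroxymethyl) compound)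
Conditions: AcOH/H2O (4:1), 40 °C
Reagents that add atoms: none
Why: Acid-catalysed ketal hydrolysis of the seven-membered acetonide is fast in mild aqueous acetic acid, which the methoxypyranone vinylogous esters tolerate.

Step 10
Reactants: 17 meso diol
Product: 18 meso cis-1,2-dicarbaldehyde
Conditions: (COCl)2, DMSO, CH2Cl2, −78 °C; i-Pr2NEt, −78 → −30 °C; pH 7 buffer; used crude
Reagents that add atoms: none
Why: In the Swern oxidation both hydroxyls are activated before base is added, so both aldehydes are released together and lactol or lactone formation from the cis-1,4-diol is avoided; the hindered base and low temperature should prevent epimerisation at C1 and C2.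

Step 11
Reactants: 18 meso cis-1,2-dicarbaldehyde
Product: 19 meso cis-1,2-dicarboxylic acid
Conditions: NaClO2, NaH2PO4, 2-methyl-2-butene (excess), t-BuOH/H2O, 0 °C → rt
Reagents that add atoms: sodium chlorite, [Na+].[O-]Cl=O
Why: The Pinnick oxidation converts aldehydes to acids under buffered conditions without α-epimerisation; a hydroxylactone formed from the half-oxidised intermediate stays in equilibrium with the open aldehyde and is oxidised on, and the alkene scavenger removes HOCl before it can chlorinate C5' of the pyranones.

Step 12
Reactants: 19 meso cis-1,2-dicarboxylic acid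
Product: 20 meso cyclobutane-1,2-dicarboxylic anhydride (C3 and C4 each bear CH3 and the methoxypyranone)
Conditions: Ac2O, 60 °C; evaporate; used directly
Reagents that add atoms: none
Why: Cyclodehydration of a cis-1,2-diacid with acetic anhydride (cyclic anhydride formation) is reliable on cyclobutanes and is possible only because C1 and C2 are cis; it gives the meso substrate for desymmetrisation.

Step 13
Reactants: 20 meso anhydride
Product: 21 (1S,2R,3S,4R)-2-(methoxycarbonyl)-3,4-bis(4-methoxy-3-methyl-2-oxo-2H-pyran-6-yl)-3,4-dimethylcyclobutane-1-carboxylic acid (target)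
Conditions: quinidine (1.1 equiv), MeOH (3 equiv), toluene, −55 °C; 1 M HCl wash
Reagents that add atoms: methanol, CO
Why: In the cinchona alkaloid-mediated desymmetrising methanolysis of a meso anhydride, quinidine acts as a chiral general base that delivers methanol to one of the two enantiotopic carbonyls (here the one on C2); since C1–C4 are already fixed relative to one another in the meso framework, this single choice should set the absolute configuration of all four stereocentres.

**Compound list**

1 | 2,3-dimethylmaleic anhydride | CC1=C(C)C(=O)OC1=O | starting material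
2 | 4,7-dihydro-2,2-dimethyl-1,3-dioxepine (acetonide of (Z)-but-2-ene-1,4-diol) | CC1(C)OC/C=C\CO1 | starting material
3 | meso cis-anti-cis photoadduct: 3,4-dimethylcyclobutane-3,4-dicarboxylic anhydride, C1 and C2 cis-fused to a 2,2-dimethyl-1,3-dioxepane; anhydride ring on face α, dioxepane CH2 groups and methyls on face β | CC3(C)OC[C@@H]1[C@H](CO3)[C@@](C)(C(=O)O4)[C@@]1(C)C4=O | intermediate
4 | dilithium cis-3,4-dicarboxylate from 3, acetonide retained | CC3(C)OC[C@@H]1[C@H](CO3)[C@@](C)(C(=O)[O-])[C@@]1(C)C(=O)[O-].[Li+].[Li+] | intermediate
5 | tetralithium bis(gem-diolate), C3 and C4 each bearing C(CH3)(OLi)2; not isolated | CC3(C)OC[C@@H]1[C@H](CO3)[C@@](C)(C(C)([O-])[O-])[C@@]1(C)C(C)([O-])[O-].[Li+].[Li+].[Li+].[Li+] | intermediate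
6 | meso bis(methyl ketone): 3,4-diacetyl-3,4-dimethylcyclobutane, acetyls cis on face α, C1/C2 acetonide retained | CC3(C)OC[C@@H]1[C@H](CO3)[C@@](C)(C(C)=O)[C@@]1(C)C(C)=O | intermediate
7 | propanoyl chloride | CCC(=O)Cl | starting material
8 | 1H-benzotriazole | c1ccc2[nH]nnc2c1 | starting material
9 | 1-propanoyl-1H-benzotriazole | CCC(=O)n1nnc2ccccc21 | intermediate
10 | meso bis(1,3-diketone): C3 and C4 each bear a 1,3-dioxopentyl arm, acetonide retained | CC3(C)OC[C@@H]1[C@H](CO3)[C@@](C)(C(=O)CC(=O)CC)[C@@]1(C)C(=O)CC(=O)CC | intermediate
11 | carbon dioxide | O=C=O | starting material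
12 | tetralithium bis(dienolate) of 10, each arm C(OLi)=CH–C(OLi)=CH–CH3; not isolated | CC3(C)OC[C@@H]1[C@H](CO3)[C@@](C)(C([O-])=CC([O-])=CC)[C@@]1(C)C([O-])=CC([O-])=CC.[Li+].[Li+].[Li+].[Li+] | intermediate
13 | bis(3,5-dioxo acid): each arm C(=O)CH2C(=O)CH(CH3)CO2H, the two new methine carbons unassigned (mixture) | CC3(C)OC[C@@H]1[C@H](CO3)[C@@](C)(C(=O)CC(=O)C(C)C(=O)O)[C@@]1(C)C(=O)CC(=O)C(C)C(=O)O | intermediate
14 | bis(mixed anhydride of 13 with acetic acid); not isolated | CC3(C)OC[C@@H]1[C@H](CO3)[C@@](C)(C(=O)CC(=O)C(C)C(=O)OC(C)=O)[C@@]1(C)C(=O)CC(=O)C(C)C(=O)OC(C)=O | intermediate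
15 | meso bis(4-hydroxy-3-methyl-2-oxo-2H-pyran-6-yl) compound, pyranones on face α, acetonide retained | CC3(C)OC[C@@H]1[C@H](CO3)[C@@](C)(c2cc(O)c(C)c(=O)o2)[C@@]1(C)c1cc(O)c(C)c(=O)o1 | intermediate
16 | meso bis(4-methoxy-3-methyl-2-oxo-2H-pyran-6-yl) acetonide | CC3(C)OC[C@@H]1[C@H](CO3)[C@@](C)(c2cc(OC)c(C)c(=O)o2)[C@@]1(C)c1cc(OC)c(C)c(=O)o1 | intermediate
17 | meso diol: cis-1,2-bis(hydroxymethyl)-3,4-dimethyl-3,4-bis(4-methoxy-3-methyl-2-oxo-2H-pyran-6-yl)cyclobutane | OC[C@@H]1[C@H](CO)[C@@](C)(c2cc(OC)c(C)c(=O)o2)[C@@]1(C)c1cc(OC)c(C)c(=O)o1 | intermediate
18 | meso cis-1,2-dicarbaldehyde of the same core | O=C[C@@H]1[C@H](C=O)[C@@](C)(c2cc(OC)c(C)c(=O)o2)[C@@]1(C)c1cc(OC)c(C)c(=O)o1 | intermediate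
19 | meso cis-1,2-dicarboxylic acid of the same core | OC(=O)[C@@H]1[C@H](C(=O)O)[C@@](C)(c2cc(OC)c(C)c(=O)o2)[C@@]1(C)c1cc(OC)c(C)c(=O)o1 | intermediate
20 | meso cyclobutane-1,2-dicarboxylic anhydride of the same core (anhydride on face β, pyranones on face α) | O=C5OC(=O)[C@@H]1[C@H]5[C@@](C)(c2cc(OC)c(C)c(=O)o2)[C@@]1(C)c1cc(OC)c(C)c(=O)o1 | intermediate
21 | (1S,2R,3S,4R)-2-(methoxycarbonyl)-3,4-bis(4-methoxy-3-methyl-2-oxo-2H-pyran-6-yl)-3,4-dimethylcyclobutane-1-carboxylic acid | COC(=O)[C@@H]1[C@H](C(=O)O)[C@@](C)(c2cc(OC)c(C)c(=O)o2)[C@@]1(C)c1cc(OC)c(C)c(=O)o1 | target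

**Totals**

Total step count: 13. Longest linear sequence: 12 steps (steps 1–3 and 5–13; step 4 is a one-step side branch).

**Steps most likely to fail**

Step 6. The tetralithium species may form incompletely through aggregation. Proton return during CO2 uptake may leave one arm uncarboxylated. The β-keto acids may lose CO2, or the acetonide may open, during the cold acidification. The fallback sets out from bis(methyl ketone) 6 and avoids the diketone polyanion altogether. Double kinetic enolisation with LiN(i-Pr)2 in the presence of Me3SiCl (THF, −78 °C, in situ quench) should give the bis(trimethylsilyl enol ether) F1. Its reaction with methylmalonyl dichloride (CC(C(=O)Cl)C(=O)Cl; Et2O, −78 °C → rt, HCl swept out with argon) is the known acylation–lactonisation route from silyl enol ethers and malonyl dichlorides to 4-hydroxy-2-pyranones. It would form C4'–C5' and O1'–C2' of both rings in one operation and return to the route at 15.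

Step 3. The addition to the hindered, poorly soluble dilithium salt may stay incomplete. Alternatively a gem-diolate may collapse before the quench, so that over-addition to a tertiary alcohol or lactone takes over. The fallback sets out from anhydride 3. Reduction with LiAlH4 (THF, 0 °C → reflux) should give the neopentyl diol F2. Swern oxidation should give the dialdehyde F3, which has no α-hydrogen and is configurationally safe. Addition of MeMgBr (THF, −78 → 0 °C) should give the bis(1-hydroxyethyl) compound F4 as a mixture of carbinol epimers. A second Swern oxidation returns to the route at 6.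

Step 13. The anhydride is flanked by two quaternary carbons and may be poorly soluble at −55 °C, so the methanolysis may be slow or poorly enantioselective, or may take the opposite sense. The fallback sets out from 20. Unselective opening (MeOH, Et3N, DMAP cat., CH2Cl2, rt) should give the racemic hemiester F5. Classical resolution follows, by fractional crystallisation of its salts with (R)-1-phenylethylamine from EtOH/EtOAc, aiming at the salt F6 of the (1S,2R,3S,4R)-acid. If the other diastereomeric salt is the less soluble one, it is removed first and F6 is taken from the mother liquor. Release with cold dilute HCl returns to the route at 21.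

**Further compounds**

F1 | step 6 | bis(trimethylsilyl enol ether) of 6 (C3 and C4 each bear C(=CH2)OSiMe3) | CC3(C)OC[C@@H]1[C@H](CO3)[C@@](C)(C(=C)O[Si](C)(C)C)[C@@]1(C)C(=C)O[Si](C)(C)C
F2 | step 3 | meso 3,4-bis(hydroxymethyl)-3,4-dimethylcyclobutane with the C1/C2 acetonide | CC3(C)OC[C@@H]1[C@H](CO3)[C@@](C)(CO)[C@@]1(C)CO
F3 | step 3 | meso 3,4-dicarbaldehyde of the same core | CC3(C)OC[C@@H]1[C@H](CO3)[C@@](C)(C=O)[C@@]1(C)C=O
F4 | step 3 | 3,4-bis(1-hydroxyethyl) compound, carbinol centres unassigned | CC3(C)OC[C@@H]1[C@H](CO3)[C@@](C)(C(C)O)[C@@]1(C)C(C)O
F5 | step 13 | racemic hemiester (21 together with its enantiomer) | COC(=O)[C@@H]1[C@H](C(=O)O)[C@@](C)(c2cc(OC)c(C)c(=O)o2)[C@@]1(C)c1cc(OC)c(C)c(=O)o1.COC(=O)[C@H]1[C@@H](C(=O)O)[C@](C)(c2cc(OC)c(C)c(=O)o2)[C@]1(C)c1cc(OC)c(C)c(=O)o1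
F6 | step 13 | (R)-1-phenylethylammonium salt of 21 | COC(=O)[C@@H]1[C@H](C(=O)[O-])[C@@](C)(c2cc(OC)c(C)c(=O)o2)[C@@]1(C)c1cc(OC)c(C)c(=O)o1.C[C@@H]([NH3+])c1ccccc1
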